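The runs were generated by integration for an exercise; the scatter is artificial.

Take the tail of the beta run first, where the feed has stopped and no more electrophile comes in.

in all of them: electrophile 10 mM (fed, over 8.0 min)

| flask | nucleophile | remark | time |
|---|---|---|---|
| zeta | 19 mM | run made earlier |  |
| beta | 39 mM | run made earlier |  |
| oak | 15.0 mM |  | 15 min |
| maple | 30.0 mM |  | 15 min |

- zeta (time / min: electrophile / %, product / %): 0.833: 9.4, 0.5; 1.50: 16.9, 2.4; 3.00: 30.2, 7.3; 6.00: 52.4, 22.0; 10.0: 58.7, 42.0
- beta (time / min: electrophile / %, product / %): 2.00: 18.3, 5.9; 4.00: 29.2, 20.9; 6.00: 37.4, 37.0; 8.00: 45.9, 53.8; 10.0: 32.4, 67.9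

(each reading ± 0.3 percentage points)

- what was read earlier has a scatter of 0.3 percentage points, one standard deviation
- percentages count the whole charge, also what has not yet gone in

- part of the electrophile that has reacted at the end, oak
- part of the electrophile that has reacted at the end, maple
- what raising the concentration of nucleophile from its lowest to its highest value here does to the part of the electrophile that has reacted (changes below 5 percentage points count as none) (it falls / no change / it rises)

What do you read from beta? Between 8.00 min and 10.0 min, electrophile falls from 45.9% to 32.4%. In beta nucleophile stands in excess, so I treat its loss as a small correction and set it aside, which makes the decay pseudo-first-order.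

What is your quantity? The tail constant, the logarithmic fall of electrophile per minute after the feed, divided by the charged c(nucleophile): 0.00447 mM⁻¹ min⁻¹.

How do you use it? Multiplying by the charged c(nucleophile) gives a loss rate. Electrophile enters steadily for 8.0 min and is lost at that rate, then simply decays until 15 min.

Does it survive a run it did not come from? For zeta at 10.0 min it gives 38.7% reacted, and the reading of product is 42.0%. That is close, though not within the scatter.

And your answers? Oak gives 51.6% and maple 76.0%.

Where is that weakest? In oak, since the constant comes from a flask with 39 mM of nucleophile, and oak has 15.0 mM against 10 mM of electrophile, so the loss of nucleophile I set aside weighs more there. I expect my oak figure to run high, although the zeta figure came out low.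

The forecast, which calls this “a slowly dying reaction”, says 50% (45% to 55%) for oak, 75% (70% to 80%) for maple, and it rises. It stands slightly below my two figures.

The flasks give 46.1% for oak and 74.3% for maple, and the trend is it rises, by 28 percentage points.

    nucleophile + acid set free ⇌ protonated nucleophile, settled at all times (K = 73000 M⁻¹)
    nucleophile + acid set free ⇌ idle adduct, settled at all times (K = 21.0 M⁻¹)
    nucleophile ⇌ dormant form (K = 0.470, k = 0.0510 min⁻¹)
    electrophile + nucleophile → acid set free + product (k = 9.10 M⁻¹ min⁻¹)

Both answers lie inside the forecast's ranges and below the tail-constant figures of 51.6% and 76.0%. With 13.0 mM of nucleophile in place of 15.0 mM, oak's answer has moved by 5 points, which takes it below the low end of the forecast's range for oak. At 15 min oak keeps 22% of its own charge of nucleophile unbound, less than the 54% of its own charge of electrophile. For the neighbour, maple with 7.5 mM of nucleophile, less than its 10 mM of electrophile, the tail constant gives 30.6%, and the flask gives 25.3%.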